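**Plan**

1. Numbering: the C12 chain runs from C1 (lactone C=O) to C12 (CH3); O1 is the oxolane oxygen (C4–O1–C7), O5 the lactone oxygen on C5.
2. Cuts: C8=C9 (cross-metathesis with a lactate-derived C9–C12 alkene), the acyl bond C1–O5 (lactonisation), and C3–C4 (radical ring closure through a temporary silicon tether on O5).
3. Enabling feature: in the oxolane ring (O1, C4–C7) O5 sits on C5, next to the acetal-type carbon C4; a SiMe2 unit on O5 carrying CH=CH–CO2Me can reach a C4 radical only through a five-membered 1,2-oxasilolane (C4–C5–O5–Si–C3).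
4. That closure forms C3–C4 on the crowded all-cis face; C3–Si is then oxidised to C3–OH with retention, O5 is released and closes the δ-lactone on the tether ester (C1), so the silicon ring is replaced by the lactone ring.
5. Forward order: oxolane ring from D-glucose (via the D-gulo furanose) → oxasilolane (key step) → δ-lactone → side chain → removal of the O6 protecting group.
6. Stereochemistry: C5 from D-glucose; C6/C7 by face-selective hydrogenation of an enol acetate; C4 by the tether (cis to O5); C3 by exo orientation in the 5-exo closure; C11 from methyl (R)-lactate; C10 by Felkin–Anh addition; E-alkene by metathesis.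

Key step: step 11

**Route**

Step 1
Reactants: 1 1,2:5,6-di-O-isopropylidene-α-D-glucofuranose
Product: 2 1,2:5,6-di-O-isopropylidene-α-D-ribo-hexofuranos-3-ulose
Conditions: Dess–Martin periodinane, CH2Cl2, rt
Reagents that add atoms: none
Why: Dess–Martin oxidation of the only free (secondary) hydroxyl should give the 3-ulose without touching the acetals; no stereocentre is formed.

Step 2
Reactants: 2 1,2:5,6-di-O-isopropylidene-α-D-ribo-hexofuranos-3-ulose
Product: 3 3-O-acetyl-1,2:5,6-di-O-isopropylidene-α-D-erythro-hex-3-enofuranose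
Conditions: Ac2O, pyridine, 60 °C
Reagents that add atoms: acetic anhydride CC(=O)OC(C)=O
Why: O-acetylation of the C3–C4 enol (enol acetate formation) erases the C4 configuration so that it can be reset in the next step.

Step 3
Reactants: 3 3-O-acetyl-1,2:5,6-di-O-isopropylidene-α-D-erythro-hex-3-enofuranose
Product: 4 3-O-acetyl-1,2:5,6-di-O-isopropylidene-α-D-gulofuranose
Conditions: H2 (1 atm), Pd/C, EtOAc, rt
Reagents that add atoms: none
Why: heterogeneous syn-hydrogenation should add both hydrogens from the convex β-face of the cis-fused furanose/dioxolane bicycle, so that O3 and the C4 side chain both end up on the α-face (D-gulo), which sets target C6 and C7.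

Step 4
Reactants: 4 3-O-acetyl-1,2:5,6-di-O-isopropylidene-α-D-gulofuranose
Product: 6 1,2:5,6-di-O-isopropylidene-3-O-(naphthalen-2-ylmethyl)-α-D-gulofuranose, via 1,2:5,6-di-O-isopropylidene-α-D-gulofuranose 5 (not isolated)
Conditions: NaOMe (cat.), MeOH, rt; evaporate; then NaH, 2-(bromomethyl)naphthalene, Bu4NI (cat.), DMF, 0 °C to rt
Reagents that add atoms: 2-(bromomethyl)naphthalene BrCc1ccc2ccccc2c1
Why: Zemplén deacetylation followed by Williamson etherification installs a naphthylmethyl (NAP) ether that tolerates acid, radicals and peroxide and can be removed by DDQ next to an alkene and esters.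

Step 5
Reactants: 6 1,2:5,6-di-O-isopropylidene-3-O-(naphthalen-2-ylmethyl)-α-D-gulofuranose
Product: 7 1,2-O-isopropylidene-3-O-(naphthalen-2-ylmethyl)-α-D-gulofuranose
Conditions: AcOH/H2O (7:3), rt to 40 °C
Reagents that add atoms: none
Why: selective acetal hydrolysis, the terminal 5,6-dioxolane being cleaved much faster than the cis-fused 1,2-acetal.

Step 6
Reactants: 7 1,2-O-isopropylidene-3-O-(naphthalen-2-ylmethyl)-α-D-gulofuranose
Product: 8 5,6-dideoxy-1,2-O-isopropylidene-3-O-(naphthalen-2-ylmethyl)-β-L-lyxo-hex-5-enofuranose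
Conditions: PPh3, I2, imidazole, toluene, 110 °C
Reagents that add atoms: none
Why: Garegg–Samuelsson deoxygenation of the vicinal diol should give the terminal alkene (target C8=CH2) without affecting the adjacent ring stereocentre.

Step 7
Reactants: 8 5,6-dideoxy-1,2-O-isopropylidene-3-O-(naphthalen-2-ylmethyl)-β-L-lyxo-hex-5-enofuranose
Product: 9 5,6-dideoxy-3-O-(naphthalen-2-ylmethyl)-L-lyxo-hex-5-enofuranose (mixture of anomers)
Conditions: aq. HCl (1 M), THF, 50 °C
Reagents that add atoms: water O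
Why: acid hydrolysis of the 1,2-acetal frees O2 (target O5) and the anomeric hydroxyl, while the NAP ether and the alkene are stable.

Step 8
Reactants: 9 5,6-dideoxy-3-O-(naphthalen-2-ylmethyl)-L-lyxo-hex-5-enofuranose
Product: 10 phenyl 5,6-dideoxy-3-O-(naphthalen-2-ylmethyl)-1-seleno-α-L-lyxo-hex-5-enofuranoside (1,2-trans anomer expected as the major one)
Conditions: N-(phenylseleno)phthalimide, PBu3, CH2Cl2, −20 °C to rt
Reagents that add atoms: N-(phenylseleno)phthalimide O=C1N([Se]c2ccccc2)C(=O)c2ccccc12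
Why: Grieco-type (Mitsunobu-like) activation of the more reactive hemiacetal hydroxyl and displacement by phenylselenolate should give the anomeric selenide with the 2-OH left free; the anomeric configuration is irrelevant because this carbon becomes a radical.

Step 9
Reactants: 11 methyl propiolate; 12 2-[dimethyl(phenyl)silyl]-4,4,5,5-tetramethyl-1,3,2-dioxaborolane
Product: 13 methyl (E)-3-[dimethyl(phenyl)silyl]prop-2-enoate
Conditions: CuSO4 (cat.), 4-picoline (cat.), H2O, rt
Reagents that add atoms: none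
Why: copper-catalysed conjugate silyl transfer from the Si–B reagent to the ynoate (syn silylcupration, then protonation) places silicon on the β-carbon and should give the (E)-β-silyl acrylate; the alkene geometry has no consequence later.

Step 10
Reactants: 10 phenyl 5,6-dideoxy-3-O-(naphthalen-2-ylmethyl)-1-seleno-α-L-lyxo-hex-5-enofuranoside; 13 methyl (E)-3-[dimethyl(phenyl)silyl]prop-2-enoate
Product: 15 phenyl 5,6-dideoxy-2-O-{[(E)-2-(methoxycarbonyl)ethenyl]dimethylsilyl}-3-O-(naphthalen-2-ylmethyl)-1-seleno-α-L-lyxo-hex-5-enofuranoside, via methyl (E)-3-{dimethyl[(trifluoromethanesulfonyl)oxy]silyl}prop-2-enoate 14 (not isolated)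
Conditions: 13, TfOH (1.0 equiv), CH2Cl2, 0 °C; then 10, 2,6-lutidine, −40 to 0 °C
Reagents that add atoms: none
Why: ipso-protodesilylation of the phenyl–silicon bond by TfOH (the electron-poor alkenyl–silicon bond is not attacked) gives the silyl triflate, which silylates the only free hydroxyl (target O5).

Step 11
Reactants: 15 phenyl 5,6-dideoxy-2-O-{[(E)-2-(methoxycarbonyl)ethenyl]dimethylsilyl}-3-O-(naphthalen-2-ylmethyl)-1-seleno-α-L-lyxo-hex-5-enofuranoside
Product: 16 bicyclic siloxane: 1,2-oxasilolane (C4–C5–O5–SiMe2–C3) cis-fused to the oxolane on the face that carries ONap (C6) and vinyl (C7); C3 bears CH2CO2Me on the convex face (cis to H-4)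
Conditions: Bu3SnH (slow addition), AIBN (cat.), benzene (0.01 M), 80 °C
Reagents that add atoms: none
Why: Bu3Sn• removes PhSe from C4 and the nucleophilic α-oxy radical adds to the silicon-bearing β-carbon (C3) of the tethered acrylate, the α-ester radical at C2 then taking hydrogen from Bu3SnH; the closest known reaction type is the temporary-silicon-connection radical C-glycosylation of anomeric selenides that carry an alkenyl- or alkynylsilyl ether on O-2. One ring is closed, the 1,2-oxasilolane C4–C5–O5–Si–C3, by 5-exo-trig attack. C4 is controlled by the tether: four atoms cannot bridge to the opposite face, so the new bond is cis to O5 and the bicycle is cis-fused, which puts C3 on the crowded all-cis face that an untethered reagent would avoid. C3 is controlled by the fold of that bicycle: the CH2CO2Me arm should take the convex (exo) position, away from the concave face occupied by the C6 ONap and C7 vinyl groups, which leaves H-3 syn to O1 and gives 3R once silicon is exchanged for OH with retention. The step needs 5-exo closure to win over 6-endo closure and over direct reduction of the C4 radical; the ester polarises the alkene so that attack at C3 gives the stabilised radical, and slow addition of Bu3SnH at high dilution keeps hydrogen transfer behind ring closure. In polar terms both carbons are electrophilic (acetal carbon C4, acrylate β-carbon C3), so the union depends on turning C4 into a radical.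

Step 12
Reactants: 16 bicyclic siloxane (1,2-oxasilolane cis-fused to the oxolane)
Product: 18 (2S,3R,3aR,7R,7aR)-2-ethenyl-7-hydroxy-3-(naphthalen-2-ylmethoxy)hexahydro-5H-furo[3,2-b]pyran-5-one, via methyl (3R)-3-[(2R,3R,4S,5S)-5-ethenyl-3-hydroxy-4-(naphthalen-2-ylmethoxy)oxolan-2-yl]-3-hydroxypropanoate 17 (not isolated)
Conditions: 30% H2O2, KF, KHCO3, THF/MeOH (1:1), rt; then camphorsulfonic acid (cat.), CH2Cl2, rt
Reagents that add atoms: hydrogen peroxide OO
Why: Tamao–Fleming oxidation of the alkoxy(dialkyl)silane converts C3–Si into C3–OH with retention and frees O5, and acid-catalysed lactonisation of the δ-hydroxy ester then closes the cis-fused δ-lactone, O5 being the only hydroxyl that can reach C1 through a six-membered ring.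

Step 13
Reactants: 19 methyl (R)-lactate
Product: 20 methyl (2R)-2-[(tert-butyldimethylsilyl)oxy]propanoate
Conditions: TBSCl, imidazole, DMF, 0 °C to rt
Reagents that add atoms: tert-butyldimethylsilyl chloride CC(C)(C)[Si](C)(C)Cl
Why: standard silylation protects the lactate hydroxyl (future O11) as a non-chelating silyl ether.

Step 14
Reactants: 20 methyl (2R)-2-[(tert-butyldimethylsilyl)oxy]propanoate
Product: 22 (3S,4R)-4-[(tert-butyldimethylsilyl)oxy]pent-1-en-3-ol, via (2R)-2-[(tert-butyldimethylsilyl)oxy]propanal 21 (not isolated)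
Conditions: i-Bu2AlH (1.1 equiv), Et2O, −78 °C; then CH2=CHMgBr, −78 to 0 °C; aq. potassium sodium tartrate
Reagents that add atoms: vinylmagnesium bromide C=C[Mg]Br
Why: partial reduction of the ester and in-situ Grignard addition to the α-silyloxy aldehyde follows the polar Felkin–Anh model (attack anti to the OTBS group) and should give mainly the 3,4-anti alcohol (new C10, S), the minor syn isomer being removed by chromatography.

Step 15
Reactants: 22 (3S,4R)-4-[(tert-butyldimethylsilyl)oxy]pent-1-en-3-ol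
Product: 23 (3S,4R)-4-[(tert-butyldimethylsilyl)oxy]pent-1-en-3-yl benzoate
Conditions: BzCl, pyridine, DMAP (cat.), CH2Cl2, 0 °C
Reagents that add atoms: benzoyl chloride O=C(Cl)c1ccccc1
Why: DMAP-catalysed acylation of the free allylic alcohol places the benzoate on O10.

Step 16
Reactants: 23 (3S,4R)-4-[(tert-butyldimethylsilyl)oxy]pent-1-en-3-yl benzoate
Product: 24 (3S,4R)-4-hydroxypent-1-en-3-yl benzoate
Conditions: HF·pyridine, THF/pyridine, 0 °C to rt
Reagents that add atoms: none
Why: acidic fluoride cleaves the silyl ether without base, which should avoid 1,2-benzoyl migration.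

Step 17
Reactants: 24 (3S,4R)-4-hydroxypent-1-en-3-yl benzoate
Product: 25 (3S,4R)-4-(acetyloxy)pent-1-en-3-yl benzoate
Conditions: Ac2O, pyridine, DMAP (cat.), CH2Cl2, 0 °C
Reagents that add atoms: acetic anhydride CC(=O)OC(C)=O
Why: fast DMAP-catalysed acetylation should trap the secondary alcohol before acyl migration can compete.

Step 18
Reactants: 18 (2S,3R,3aR,7R,7aR)-2-ethenyl-7-hydroxy-3-(naphthalen-2-ylmethoxy)hexahydro-5H-furo[3,2-b]pyran-5-one; 25 (3S,4R)-4-(acetyloxy)pent-1-en-3-yl benzoate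
Product: 26 (2R,3S,4E)-2-(acetyloxy)-5-[(2S,3R,3aR,7R,7aR)-7-hydroxy-3-(naphthalen-2-ylmethoxy)-5-oxohexahydro-2H-furo[3,2-b]pyran-2-yl]pent-4-en-3-yl benzoate
Conditions: second-generation Hoveyda–Grubbs catalyst (10 mol %), 25 (3 equiv), CH2Cl2, 40 °C
Reagents that add atoms: none
Why: olefin cross-metathesis of two allylic-oxygenated terminal alkenes that homodimerise slowly, with the small partner in excess, should give the E-1,2-disubstituted alkene with loss of ethene.

Step 19
Reactants: 26 (2R,3S,4E)-2-(acetyloxy)-5-[(2S,3R,3aR,7R,7aR)-7-hydroxy-3-(naphthalen-2-ylmethoxy)-5-oxohexahydro-2H-furo[3,2-b]pyran-2-yl]pent-4-en-3-yl benzoate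
Product: 27 (2R,3S,4E)-2-(acetyloxy)-5-[(2S,3R,3aR,7R,7aR)-3,7-dihydroxy-5-oxohexahydro-2H-furo[3,2-b]pyran-2-yl]pent-4-en-3-yl benzoate
Conditions: DDQ, CH2Cl2/H2O (18:1), rt
Reagents that add atoms: none
Why: oxidative cleavage of the electron-rich naphthylmethyl ether by DDQ (benzylic cation, then hemiacetal) should free O6 without affecting the esters, the lactone or the alkene.

**Compound list**

1 | 1,2:5,6-di-O-isopropylidene-α-D-glucofuranose | CC1(C)OC[C@@H](O1)[C@H]2O[C@@H]3OC(C)(C)O[C@@H]3[C@H]2O | starting material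
2 | 1,2:5,6-di-O-isopropylidene-α-D-ribo-hexofuranos-3-ulose | CC1(C)OC[C@@H](O1)[C@H]2O[C@@H]3OC(C)(C)O[C@@H]3C2=O | intermediate
3 | 3-O-acetyl-1,2:5,6-di-O-isopropylidene-α-D-erythro-hex-3-enofuranose | CC1(C)OC[C@@H](O1)C2=C(OC(C)=O)[C@H]3OC(C)(C)O[C@H]3O2 | intermediate
4 | 3-O-acetyl-1,2:5,6-di-O-isopropylidene-α-D-gulofuranose | CC1(C)OC[C@@H](O1)[C@@H]2O[C@@H]3OC(C)(C)O[C@@H]3[C@@H]2OC(C)=O | intermediate
5 | 1,2:5,6-di-O-isopropylidene-α-D-gulofuranose | CC1(C)OC[C@@H](O1)[C@@H]2O[C@@H]3OC(C)(C)O[C@@H]3[C@@H]2O | intermediate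
6 | 1,2:5,6-di-O-isopropylidene-3-O-(naphthalen-2-ylmethyl)-α-D-gulofuranose | CC1(C)OC[C@@H](O1)[C@@H]2O[C@@H]3OC(C)(C)O[C@@H]3[C@@H]2OCc4ccc5ccccc5c4 | intermediate
7 | 1,2-O-isopropylidene-3-O-(naphthalen-2-ylmethyl)-α-D-gulofuranose | OC[C@@H](O)[C@@H]1O[C@@H]2OC(C)(C)O[C@@H]2[C@@H]1OCc3ccc4ccccc4c3 | intermediate
8 | 5,6-dideoxy-1,2-O-isopropylidene-3-O-(naphthalen-2-ylmethyl)-β-L-lyxo-hex-5-enofuranose | C=C[C@@H]1O[C@@H]2OC(C)(C)O[C@@H]2[C@@H]1OCc3ccc4ccccc4c3 | intermediate
9 | 5,6-dideoxy-3-O-(naphthalen-2-ylmethyl)-L-lyxo-hex-5-enofuranose (mixture of anomers) | C=C[C@@H]1OC(O)[C@H](O)[C@@H]1OCc2ccc3ccccc3c2 | intermediate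
10 | phenyl 5,6-dideoxy-3-O-(naphthalen-2-ylmethyl)-1-seleno-α-L-lyxo-hex-5-enofuranoside | C=C[C@@H]1O[C@@H]([Se]c2ccccc2)[C@H](O)[C@@H]1OCc3ccc4ccccc4c3 | intermediate
11 | methyl propiolate | C#CC(=O)OC | starting material
12 | 2-[dimethyl(phenyl)silyl]-4,4,5,5-tetramethyl-1,3,2-dioxaborolane | C[Si](C)(c1ccccc1)B2OC(C)(C)C(C)(C)O2 | starting material
13 | methyl (E)-3-[dimethyl(phenyl)silyl]prop-2-enoate | COC(=O)/C=C/[Si](C)(C)c1ccccc1 | intermediate
14 | methyl (E)-3-{dimethyl[(trifluoromethanesulfonyl)oxy]silyl}prop-2-enoate | COC(=O)/C=C/[Si](C)(C)OS(=O)(=O)C(F)(F)F | intermediate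
15 | phenyl 5,6-dideoxy-2-O-{[(E)-2-(methoxycarbonyl)ethenyl]dimethylsilyl}-3-O-(naphthalen-2-ylmethyl)-1-seleno-α-L-lyxo-hex-5-enofuranoside | C=C[C@@H]1O[C@@H]([Se]c2ccccc2)[C@H](O[Si](C)(C)/C=C/C(=O)OC)[C@@H]1OCc3ccc4ccccc4c3 | intermediate
16 | bicyclic siloxane: 1,2-oxasilolane (C4–C5–O5–SiMe2–C3) cis-fused to the oxolane on the face of ONap and vinyl; CH2CO2Me on C3 on the convex face (cis to H-4) | C=C[C@@H]1O[C@@H]2[C@@H](CC(=O)OC)[Si](C)(C)O[C@@H]2[C@@H]1OCc3ccc4ccccc4c3 | intermediate
17 | methyl (3R)-3-[(2R,3R,4S,5S)-5-ethenyl-3-hydroxy-4-(naphthalen-2-ylmethoxy)oxolan-2-yl]-3-hydroxypropanoate | C=C[C@@H]1O[C@H]([C@H](O)CC(=O)OC)[C@H](O)[C@@H]1OCc2ccc3ccccc3c2 | intermediate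
18 | (2S,3R,3aR,7R,7aR)-2-ethenyl-7-hydroxy-3-(naphthalen-2-ylmethoxy)hexahydro-5H-furo[3,2-b]pyran-5-one | C=C[C@@H]1O[C@H]2[C@H](OC(=O)C[C@H]2O)[C@@H]1OCc3ccc4ccccc4c3 | intermediate
19 | methyl (R)-lactate | C[C@@H](O)C(=O)OC | starting material
20 | methyl (2R)-2-[(tert-butyldimethylsilyl)oxy]propanoate | C[C@@H](O[Si](C)(C)C(C)(C)C)C(=O)OC | intermediate
21 | (2R)-2-[(tert-butyldimethylsilyl)oxy]propanal | C[C@@H](O[Si](C)(C)C(C)(C)C)C=O | intermediate
22 | (3S,4R)-4-[(tert-butyldimethylsilyl)oxy]pent-1-en-3-ol | C[C@@H](O[Si](C)(C)C(C)(C)C)[C@@H](O)C=C | intermediate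
23 | (3S,4R)-4-[(tert-butyldimethylsilyl)oxy]pent-1-en-3-yl benzoate | C[C@@H](O[Si](C)(C)C(C)(C)C)[C@@H](OC(=O)c1ccccc1)C=C | intermediate
24 | (3S,4R)-4-hydroxypent-1-en-3-yl benzoate | C[C@@H](O)[C@@H](OC(=O)c1ccccc1)C=C | intermediate
25 | (3S,4R)-4-(acetyloxy)pent-1-en-3-yl benzoate | C[C@@H](OC(C)=O)[C@@H](OC(=O)c1ccccc1)C=C | intermediate
26 | (2R,3S,4E)-2-(acetyloxy)-5-[(2S,3R,3aR,7R,7aR)-7-hydroxy-3-(naphthalen-2-ylmethoxy)-5-oxohexahydro-2H-furo[3,2-b]pyran-2-yl]pent-4-en-3-yl benzoate | CC(=O)O[C@H](C)[C@H](/C=C/[C@@H]1O[C@H]2[C@H](OC(=O)C[C@H]2O)[C@@H]1OCc3ccc4ccccc4c3)OC(=O)c5ccccc5 | intermediate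
27 | (2R,3S,4E)-2-(acetyloxy)-5-[(2S,3R,3aR,7R,7aR)-3,7-dihydroxy-5-oxohexahydro-2H-furo[3,2-b]pyran-2-yl]pent-4-en-3-yl benzoate | CC(=O)O[C@H](C)[C@H](/C=C/[C@@H]1O[C@H]2[C@H](OC(=O)C[C@H]2O)[C@@H]1O)OC(=O)c1ccccc1 | target

**Step count**

Total: 19 steps. Longest linear sequence: 13 steps (1 → 27 through steps 1–8, 10, 11, 12, 18 and 19).

**Steps most likely to fail**

1. Step 11 (radical ring closure). The acrylate arm may turn toward the concave face in the 5-exo transition state (poor facial selectivity at C3), or hydrogen transfer to the C4 radical may outrun ring closure. The fallback sets out from 10, comes back at 17 (and so at 18), and moves the C3 stereocentre out of the ring closure. Silylation of 10 (imidazole, CH2Cl2) with methyl 3-[chloro(dimethyl)silyl]prop-2-ynoate F1 (from 11, LiN(SiMe3)2, −78 °C, then excess Me2SiCl2) would give the alkynylsilyl ether phenyl 5,6-dideoxy-2-O-{[2-(methoxycarbonyl)ethynyl]dimethylsilyl}-3-O-(naphthalen-2-ylmethyl)-1-seleno-α-L-lyxo-hex-5-enofuranoside F2. 5-exo-dig closure (Bu3SnH, AIBN) onto the activated alkyne should give the cis-fused exocyclic alkenylsilane F3, in which C3 is still sp2. Tamao–Fleming oxidation of the alkenyl–silicon bond should give the β-keto ester methyl 3-[5-ethenyl-3-hydroxy-4-(naphthalen-2-ylmethoxy)oxolan-2-yl]-3-oxopropanoate F4 (ring configuration as in 17) with O5 free. Hydroxyl-directed Evans–Saksena reduction (Me4NBH(OAc)3, MeCN/AcOH, −30 °C) delivered from O5 should then give the 1,3-anti diol 17, which lactonises to 18 as in step 12.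

2. Step 18 (cross-metathesis). Coupling of the hindered vinyl group next to the cis C6 substituent may be sluggish, so that homodimerisation of 25 dominates. The fallback sets out from 18, comes back at 26, and replaces metathesis by carbonyl olefination. Lemieux–Johnson cleavage (OsO4 cat., NaIO4, 2,6-lutidine, dioxane/H2O) would give the aldehyde (2R,3S,3aR,7R,7aR)-7-hydroxy-3-(naphthalen-2-ylmethoxy)-5-oxohexahydro-2H-furo[3,2-b]pyran-2-carbaldehyde F5. Wittig reaction in toluene with the stabilised ylide (3R)-3-(acetyloxy)-1-(triphenylphosphoranylidene)butan-2-one F6 (from (R)-2-acetoxypropanoyl chloride and two equivalents of Ph3P=CH2) should give the E-enone F7 (C10 ketone, C11 acetate in place). Corey–Bakshi–Shibata reduction (the (S)-oxazaborolidine should be the matching catalyst if the alkenyl group acts as the large substituent; catecholborane, −78 °C) should give the (10S)-allylic alcohol F8. Benzoylation of the unhindered allylic hydroxyl (BzCl, 2,4,6-collidine, −40 °C), the C3 hydroxyl lying on the concave face of the bicycle, would return 26.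

3. Step 8 (anomeric selenide). Chemoselectivity of the hemiacetal activation may be lost, with the vicinal 2-OH competing or elimination toward the glycal. The fallback sets out from 9, comes back at 10, and uses Lewis-acid glycosidation with neighbouring-group participation. Ac2O/pyridine would give the 1,2-di-O-acetyl-5,6-dideoxy-3-O-(naphthalen-2-ylmethyl)-L-lyxo-hex-5-enofuranose F9. PhSeH with BF3·OEt2 (CH2Cl2, 0 °C) should give, through the acetoxonium ion, phenyl 2-O-acetyl-5,6-dideoxy-3-O-(naphthalen-2-ylmethyl)-1-seleno-α-L-lyxo-hex-5-enofuranoside F10. Zemplén deacetylation (NaOMe cat., MeOH) then returns 10.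

Further compounds
F1 | step 11 | methyl 3-[chloro(dimethyl)silyl]prop-2-ynoate | COC(=O)C#C[Si](C)(C)Cl
F2 | step 11 | phenyl 5,6-dideoxy-2-O-{[2-(methoxycarbonyl)ethynyl]dimethylsilyl}-3-O-(naphthalen-2-ylmethyl)-1-seleno-α-L-lyxo-hex-5-enofuranoside | C=C[C@@H]1O[C@@H]([Se]c2ccccc2)[C@H](O[Si](C)(C)C#CC(=O)OC)[C@@H]1OCc3ccc4ccccc4c3
F3 | step 11 | cis-fused bicyclic alkenylsilane: 1,2-oxasilolane (C4–C5–O5–SiMe2–C3) with exocyclic C3=CH–CO2Me (E/Z mixture), ONap and vinyl as in 16 | C=C[C@@H]1O[C@@H]2C(=CC(=O)OC)[Si](C)(C)O[C@@H]2[C@@H]1OCc3ccc4ccccc4c3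
F4 | step 11 | methyl 3-[5-ethenyl-3-hydroxy-4-(naphthalen-2-ylmethoxy)oxolan-2-yl]-3-oxopropanoate (ring configuration as in 17) | C=C[C@@H]1O[C@H](C(=O)CC(=O)OC)[C@H](O)[C@@H]1OCc2ccc3ccccc3c2
F5 | step 18 | (2R,3S,3aR,7R,7aR)-7-hydroxy-3-(naphthalen-2-ylmethoxy)-5-oxohexahydro-2H-furo[3,2-b]pyran-2-carbaldehyde | O=C[C@@H]1O[C@H]2[C@H](OC(=O)C[C@H]2O)[C@@H]1OCc3ccc4ccccc4c3
F6 | step 18 | (3R)-3-(acetyloxy)-1-(triphenylphosphoranylidene)butan-2-one | C[C@@H](OC(C)=O)C(=O)C=P(c1ccccc1)(c1ccccc1)c1ccccc1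
F7 | step 18 | E-enone: C10 ketone analogue of 26 lacking the benzoate, (2R)-2-(acetyloxy)-3-oxopent-4-enyl chain on the bicyclic core of 18 | CC(=O)O[C@H](C)C(=O)/C=C/[C@@H]1O[C@H]2[C@H](OC(=O)C[C@H]2O)[C@@H]1OCc3ccc4ccccc4c3
F8 | step 18 | (10S)-allylic alcohol: 26 with free hydroxyl in place of the benzoate | CC(=O)O[C@H](C)[C@@H](O)/C=C/[C@@H]1O[C@H]2[C@H](OC(=O)C[C@H]2O)[C@@H]1OCc3ccc4ccccc4c3
F9 | step 8 | 1,2-di-O-acetyl-5,6-dideoxy-3-O-(naphthalen-2-ylmethyl)-L-lyxo-hex-5-enofuranose (mixture of anomers) | C=C[C@@H]1OC(OC(C)=O)[C@H](OC(C)=O)[C@@H]1OCc2ccc3ccccc3c2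
F10 | step 8 | phenyl 2-O-acetyl-5,6-dideoxy-3-O-(naphthalen-2-ylmethyl)-1-seleno-α-L-lyxo-hex-5-enofuranoside | C=C[C@@H]1O[C@@H]([Se]c2ccccc2)[C@H](OC(C)=O)[C@@H]1OCc3ccc4ccccc4c3
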